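**Assumption:** the enol tautomers of the triketone rings are treated as one compound, and the target has no stereocenter. Both acylphloroglucinols 1 and 3 are taken as catalogue compounds.

**Retrosynthetic overview**
- The target is two enolized 2-acylcyclohexane-1,3,5-trione rings, ring A (acetyl) and ring B (butanoyl), joined C3–CH2–C3'. Route locants: C1 bears the acyl group, C2/C4/C6 bear oxygen, C3 bears the bridge, and C5 is the quaternary C(CH3)2 carbon, the only sp3 ring atom.
- Key disconnection: all four C5–CH3 and C5'–CH3 bonds at once, back to the fully aromatic hexaphenol diarylmethane 5. One fourfold C-methylation dearomatizes ring A and ring B and sets both quaternary carbons in the last operation.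
- Second disconnection: the aryl C3–CH2 bond of 5, formed from ortho-quinone methide 4 (released from Mannich base 2 of phloracetophenone 1) and phlorbutyrophenone 3. The two acyl groups differentiate the halves from the start.
- Ring order: no ring is closed. Both carbocycles come from the commercial acylphloroglucinols and are converted together from benzenoid to cross-conjugated triketone rings in step 3.

Key step: step 3

**Step 1**
Reactants: 1 1-(2,4,6-trihydroxyphenyl)ethan-1-one (phloracetophenone)
Product: 2 1-{3-[(dimethylamino)methyl]-2,4,6-trihydroxyphenyl}ethan-1-one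
Conditions: 37% aq. CH2O (1.0 equiv), 40% aq. Me2NH (1.0 equiv), EtOH, 0 °C to rt
Reagents that add atoms: formaldehyde C=O; dimethylamine CNC
Why: Mannich reaction, in which the iminium ion from formaldehyde and dimethylamine attacks one of the two equivalent free ring carbons of the phloroglucinol nucleus, and the zwitterionic mono-Mannich base should separate from ethanol before a second aminomethylation sets in.

**Step 2**
Reactants: 2 1-{3-[(dimethylamino)methyl]-2,4,6-trihydroxyphenyl}ethan-1-one; 3 1-(2,4,6-trihydroxyphenyl)butan-1-one (phlorbutyrophenone)
Product: 5 1-{3-[(3-acetyl-2,4,6-trihydroxyphenyl)methyl]-2,4,6-trihydroxyphenyl}butan-1-one, via ortho-quinone methide 4 (not isolated)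
Conditions: 3 (3 equiv), 1,4-dioxane, 100 °C, N2 sweep
Reagents that add atoms: none
Why: Thermal retro-Mannich loss of dimethylamine from 2 releases ortho-quinone methide 4, which is trapped by Friedel–Crafts-type conjugate addition of one of the two equivalent free ring carbons of 3 (in excess, so that cross-coupling outruns self-coupling), and rearomatization gives the unsymmetrical diarylmethane.

**Step 3**
Reactants: 5 1-{3-[(3-acetyl-2,4,6-trihydroxyphenyl)methyl]-2,4,6-trihydroxyphenyl}butan-1-one
Product: 7 2-acetyl-4-[(5-butanoyl-2,6-dihydroxy-3,3-dimethyl-4-oxocyclohexa-1,5-dien-1-yl)methyl]-3,5-dihydroxy-6,6-dimethylcyclohexa-2,4-dien-1-one (the target), via bis(C-methyl) hexaphenol 6 (not isolated)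
Conditions: NaOMe (8 equiv), MeI (4.4 equiv), MeOH, 0 °C to rt; then 1 M HCl
Reagents that add atoms: iodomethane CI
Why: NaOMe turns each acylphloroglucinol ring of 5 into a polyphenoxide whose only unsubstituted ring carbon (C5, C5') attacks MeI by SN2 to give 6, and a second SN2 methylation at the same carbon makes it quaternary, so that the ring can no longer rearomatize and settles as the enolized 2-acylcyclohexane-1,3,5-trione. The closest known reaction type is the dearomative gem-dimethylation of acylphloroglucinols and their 3-alkyl congeners with NaOMe and MeI, here run on both rings of one diarylmethane in the same flask. No ring is closed and no stereocenter is formed. The step needs C- over O-methylation, which the protic solvent, the sodium counter-ion and the soft electrophile favor. It also needs the second methyl group of each ring to enter at C5/C5' and not at the bridge-bearing C3/C3', which should follow from sterics, because C5 carries only a methyl group whereas C3 carries the bulky arylmethyl arm. The reaction should stop at four methyl groups, because each dearomatized ring is a strongly acidic vinylogous acid whose delocalized anion is a poor carbon nucleophile and because MeI is charged close to stoichiometry.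

**Compound list**
1 | 1-(2,4,6-trihydroxyphenyl)ethan-1-one (phloracetophenone) | CC(=O)c1c(O)cc(O)cc1O | starting material
2 | 1-{3-[(dimethylamino)methyl]-2,4,6-trihydroxyphenyl}ethan-1-one | CC(=O)c1c(O)cc(O)c(CN(C)C)c1O | intermediate
3 | 1-(2,4,6-trihydroxyphenyl)butan-1-one (phlorbutyrophenone) | CCCC(=O)c1c(O)cc(O)cc1O | starting material
4 | 2-acetyl-3,5-dihydroxy-6-methylidenecyclohexa-2,4-dien-1-one (ortho-quinone methide, not isolated) | CC(=O)C1=C(O)C=C(O)C(=C)C1=O | intermediate
5 | 1-{3-[(3-acetyl-2,4,6-trihydroxyphenyl)methyl]-2,4,6-trihydroxyphenyl}butan-1-one | CCCC(=O)c1c(O)cc(O)c(Cc2c(O)cc(O)c(C(C)=O)c2O)c1O | intermediate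
6 | 1-{3-[(3-acetyl-2,4,6-trihydroxy-5-methylphenyl)methyl]-2,4,6-trihydroxy-5-methylphenyl}butan-1-one (not isolated) | CCCC(=O)c1c(O)c(C)c(O)c(Cc2c(O)c(C)c(O)c(C(C)=O)c2O)c1O | intermediate
7 | 2-acetyl-4-[(5-butanoyl-2,6-dihydroxy-3,3-dimethyl-4-oxocyclohexa-1,5-dien-1-yl)methyl]-3,5-dihydroxy-6,6-dimethylcyclohexa-2,4-dien-1-one | CCCC(=O)C1=C(O)C(CC2=C(O)C(C)(C)C(=O)C(C(C)=O)=C2O)=C(O)C(C)(C)C1=O | target

**Total step count:** 3
**Longest linear sequence:** 3 steps (1 → 2 → 5 → 7)

**Steps most likely to fail**

Step 3. The second methyl group of a ring may enter at the bridge-bearing carbon, after which retro-Michael loss of the bridge would cleave and scramble the dimer. Under- or over-methylation and O-methylation would further split the material. The fallback dearomatizes before the bridge is made and adds the acetyl group last, so that every bond is formed at the only open position. It sets out from 3. Gem-dimethylation of the monomer (NaOMe, MeI, MeOH) should give 2-butanoyl-3,5-dihydroxy-6,6-dimethylcyclohexa-2,4-dien-1-one (butyrylfilicinic acid) F1. Part of it is deacylated in hot aqueous mineral acid (retro-Friedel–Crafts cleavage) to 3,5-dihydroxy-4,4-dimethylcyclohexa-2,5-dien-1-one (filicinic acid) F2. The rest is aminomethylated (CH2O, Me2NH, EtOH) to 2-butanoyl-4-[(dimethylamino)methyl]-3,5-dihydroxy-6,6-dimethylcyclohexa-2,4-dien-1-one F3. Heating F3 with an excess of F2 in dioxane (elimination of dimethylamine, then conjugate addition) should give 2-butanoyl-4-[(2,6-dihydroxy-3,3-dimethyl-4-oxocyclohexa-1,5-dien-1-yl)methyl]-3,5-dihydroxy-6,6-dimethylcyclohexa-2,4-dien-1-one F4. C-Acetylation of its single remaining ring CH (Ac2O, BF3·OEt2, via the enol acetate and acyl shift) comes back to the route at 7.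

Step 2. The ortho-quinone methide may be captured by Mannich base 2 or by product 5 faster than by the acyl-deactivated ring of 3, which would give symmetrical and oligomeric methylene-bridged material. The fallback bridges first to a more nucleophilic, acyl-free partner and introduces the butanoyl group afterwards. It sets out from 2, which is heated with a large excess of benzene-1,3,5-triol (phloroglucinol) in dioxane to give 1-{2,4,6-trihydroxy-3-[(2,4,6-trihydroxyphenyl)methyl]phenyl}ethan-1-one F5. Friedel–Crafts acylation with butanoic acid and BF3·OEt2 should then occur on the acyl-free, more electron-rich ring, whose two open positions are equivalent. This comes back to the route at 5.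

Step 1. A second aminomethylation at the other free ring carbon, or early condensation of the Mannich base with unreacted 1, may consume the material. The fallback brings in the one-carbon unit as a deactivating formyl group, so that substitution stops after one carbon. It sets out from 1. Vilsmeier–Haack formylation (POCl3, DMF, then water) should give 3-acetyl-2,4,6-trihydroxybenzaldehyde F6. Reductive amination of the aldehyde (Me2NH, NaBH(OAc)3, 1,2-dichloroethane) comes back to the route at 2.

**Further compounds**
F1 | step 3 | 2-butanoyl-3,5-dihydroxy-6,6-dimethylcyclohexa-2,4-dien-1-one (butyrylfilicinic acid) | CCCC(=O)C1=C(O)C=C(O)C(C)(C)C1=O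
F2 | step 3 | 3,5-dihydroxy-4,4-dimethylcyclohexa-2,5-dien-1-one (filicinic acid) | CC1(C)C(O)=CC(=O)C=C1O
F3 | step 3 | 2-butanoyl-4-[(dimethylamino)methyl]-3,5-dihydroxy-6,6-dimethylcyclohexa-2,4-dien-1-one | CCCC(=O)C1=C(O)C(CN(C)C)=C(O)C(C)(C)C1=O
F4 | step 3 | 2-butanoyl-4-[(2,6-dihydroxy-3,3-dimethyl-4-oxocyclohexa-1,5-dien-1-yl)methyl]-3,5-dihydroxy-6,6-dimethylcyclohexa-2,4-dien-1-one | CCCC(=O)C1=C(O)C(CC2=C(O)C(C)(C)C(=O)C=C2O)=C(O)C(C)(C)C1=O
F5 | step 2 | 1-{2,4,6-trihydroxy-3-[(2,4,6-trihydroxyphenyl)methyl]phenyl}ethan-1-one | CC(=O)c1c(O)cc(O)c(Cc2c(O)cc(O)cc2O)c1O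
F6 | step 1 | 3-acetyl-2,4,6-trihydroxybenzaldehyde | CC(=O)c1c(O)cc(O)c(C=O)c1O
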